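Follow the free catalyst, not the substrate.

| flask | substrate | free catalyst | time | remark |
|---|---|---|---|---|
| violet | 0.010 M | 1.1 mM | 20 h | everything together in a closed stirred flask, run for 20 h |
| amber | 0.010 M (fed, over 16.0 h) | 1.1 mM | 20 h | a stirred flask in which substrate is dosed at a steady rate over 16.0 h without added volume, worked up at 20 h |
| ochre | 0.010 M | 1.1 mM |  | a single well-mixed tank run continuously and read at steady state, 20 h in it on average |

    substrate + free catalyst → spent catalyst (k1 = 35.9 M⁻¹ h⁻¹)
    substrate → intermediate (k2 = 0.343 h⁻¹)
    free catalyst + intermediate ⇌ free catalyst + target (K3 = 1.65, k3 = 522 M⁻¹ h⁻¹)

- the stated concentrations are those of everything mixed, before any reaction; amounts are the same in each set-up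
- the feed brings no volume worth counting
- run time (violet): 20 h

1. the set-up with the highest amount of target at the outlet or at the end, in percent of the substrate put in ("none" if the first two lie within 2 percentage points) (violet / amber / ochre / none)
2. amount of target at the outlet or at the end, in percent of the substrate put in, violet
3. amount of target at the outlet or at the end, in percent of the substrate put in, amber
4. amount of target at the outlet or at the end, in percent of the substrate put in, ochre

1. Substrate leaves by two ways, and both are first order in it. I divided the rate of spending free catalyst by the rate of making intermediate, and substrate and time cancelled. Integrating gave c(intermediate) + c(target) = 9.55 mM · ln(charged over present c(free catalyst)). Dosing does not change this law.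

2. I took two extremes. With no catalyst spent, the whole charge reaches the reversible pair, and equilibrium puts 62.3% of it in target. If the whole catalyst charge took its equal amount of substrate, the same split applied to the remaining substrate gives 55.4%.

3. Violet lies between them, since its spent catalyst lies between none and the whole charge. I solved the law with substrate gone, in two passes. The first pass gave 0.386 mM. The second gave the surviving catalyst, the free catalyst left once substrate is consumed: 0.416 mM. That set violet's ceiling at 58.0%, above 55.4% and below 62.3%.

4. The surviving catalyst also gives the pair's relaxation rate, 0.349 h⁻¹. Its time, 2.87 h, is shorter than the 20 h run, so I put violet at its ceiling.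

5. Amber shares that ceiling, but its feed stops 4.00 h before the reading, less than two relaxation times, so I placed it lower. Ochre's outlet carries at least 11.6% of the substrate unreacted. Its ceiling is therefore 55.1%, lower than violet's.

The forecast gave violet, with 57.7%, 50.4% and 46.8%, its violet figure a little lower than my ceiling, starting from this: “Both the substrate and the catalyst kill are first order in substrate”.

The simulation gave violet: violet 57.6%, amber 50.5%, ochre 46.8%. Violet ended with 37.7% of its catalyst charge free, and my surviving catalyst was 37.8% of the charge. Amber, read at 200 h, held 58.0% of the substrate charge as target and 37.7% of its catalyst charge free.

The neighbour is violet charged with 0.280 mM free catalyst. The same two passes gave a surviving catalyst of 0.100 mM, which is 35.7% of its charge. Its ceiling came to 61.1%, higher than violet's. Its relaxation time came to 11.9 h, longer than violet's. The neighbour ended with 35.8% of its catalyst charge free and 50.2% of the substrate charge as intermediate. Its target at 20.0 h stood at 47.9%.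

The numbers of this flask are assumed, and the outcome is calculated.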